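**Retrosynthetic overview**
- Target ⇐ free phenol by O‑sulfation ⇐ aryl aldehyde by Baeyer–Villiger/Dakin oxidation. The formyl group of 3,5‑dibromosalicylaldehyde is the masked sulfate‑bearing oxygen of ring A (the sulfated ring).
- Key disconnection: the hindered A–O–B ether bond. The ring‑B carbon is converted in situ, through its C–I bond, into an aryl(trimethoxyphenyl)‑λ3‑iodane (aryl cation equivalent) and joined to the salicylaldehyde phenoxide.
- The B–O–C ether bond is made the same way one step earlier, from a 2,4‑dibromophenyl cation equivalent and the ring‑B iodophenol. Ring B therefore reacts first as an O‑nucleophile and then as a reversed‑polarity C‑electrophile, with no protecting groups.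
- Ring B (2,3,4‑tribromo‑6‑iodophenol) comes from 5‑bromo‑2‑iodophenol by double bromination.
- No ring is formed: three purchased benzene rings are joined in the order C–B, then (CB)–A.

Assumption: the target has no stereocentre (it is achiral), and the hydrogen sulfate is isolated in the protonated form drawn, by H+ ion exchange of the first‑formed pyridinium salt.

**Route**

Step 1
Reactants: 1 5‑bromo‑2‑iodophenol
Product: 2 2,3,4‑tribromo‑6‑iodophenol
Conditions: NBS (2.1 equiv), NH4OAc (10 mol%), MeCN, 0 °C → rt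
Reagents that add atoms: N‑bromosuccinimide, O=C1CCC(=O)N1Br
Why: Electrophilic aromatic bromination (SEAr) in which OH directs to its open para and ortho carbons (both also ortho to the existing Br), and the low Br2 level from NBS limits ipso‑bromodeiodination; no stereocentre is formed.

Step 2
Reactants: 3 2,4‑dibromo‑1‑iodobenzene; 4 1,3,5‑trimethoxybenzene; 2 2,3,4‑tribromo‑6‑iodophenol
Product: 7 1,2,3‑tribromo‑4‑(2,4‑dibromophenoxy)‑5‑iodobenzene, via 2,4‑dibromo‑1‑[hydroxy(tosyloxy)‑λ3‑iodanyl]benzene 5 (not isolated), via (2,4‑dibromophenyl)(2,4,6‑trimethoxyphenyl)iodonium tosylate 6 (not isolated)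
Conditions: (i) 3 (1.3 equiv), mCPBA (1.3 equiv), TsOH·H2O (1.3 equiv), MeCN, 55 °C; (ii) 4 (1.3 equiv), rt; (iii) 2 (1.0 equiv), K2CO3 (4 equiv), 70 °C
Reagents that add atoms: none
Why: One‑pot Koser oxidation, SEAr ligand exchange with 4 and metal‑free ligand coupling (diaryliodonium O‑arylation), in which the electron‑poor ortho‑bromo aryl of 6 transfers in preference to the trimethoxyphenyl dummy and, with no transition metal present, the C–I and C–Br bonds of 2 survive.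

Step 3
Reactants: 7 1,2,3‑tribromo‑4‑(2,4‑dibromophenoxy)‑5‑iodobenzene; 4 1,3,5‑trimethoxybenzene; 8 3,5‑dibromo‑2‑hydroxybenzaldehyde
Product: 11 3,5‑dibromo‑2‑[3,4,5‑tribromo‑2‑(2,4‑dibromophenoxy)phenoxy]benzaldehyde, via 1,2,3‑tribromo‑4‑(2,4‑dibromophenoxy)‑5‑[hydroxy(tosyloxy)‑λ3‑iodanyl]benzene 9 (not isolated), via [3,4,5‑tribromo‑2‑(2,4‑dibromophenoxy)phenyl](2,4,6‑trimethoxyphenyl)iodonium tosylate 10 (not isolated)
Conditions: (i) 7 (1.0 equiv), mCPBA (1.05 equiv), TsOH·H2O (1.05 equiv), MeCN–DCE 1:1, 60 °C; (ii) 4 (1.1 equiv), rt; (iii) 8 (2.0 equiv), K2CO3 (5 equiv), 80 °C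
Reagents that add atoms: none
Why: Key fragment union by the same Koser oxidation/ligand exchange/ligand coupling sequence, in which the C–I carbon of 7 becomes an aryl cation equivalent and its tribromo, ortho‑aryloxy aryl group (ortho effect) is delivered to the acidic, di‑ortho‑substituted phenoxide of 8 through an inner‑sphere reductive elimination at iodine that tolerates hindered, weakly nucleophilic phenoxides and leaves all seven C–Br bonds and the aldehyde intact.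

Step 4
Reactants: 11 3,5‑dibromo‑2‑[3,4,5‑tribromo‑2‑(2,4‑dibromophenoxy)phenoxy]benzaldehyde
Product: 13 3,5‑dibromo‑2‑[3,4,5‑tribromo‑2‑(2,4‑dibromophenoxy)phenoxy]phenol, via 3,5‑dibromo‑2‑[3,4,5‑tribromo‑2‑(2,4‑dibromophenoxy)phenoxy]phenyl formate 12 (not isolated)
Conditions: mCPBA (2 equiv), CH2Cl2, 40 °C; then HCl (cat.), MeOH, rt
Reagents that add atoms: m‑chloroperoxybenzoic acid, OOC(=O)c1cccc(Cl)c1
Why: Baeyer–Villiger (Dakin‑type) oxidation in which the ortho‑aryloxy donor favours aryl over hydride migration in the Criegee adduct to give formate 12, which acid‑catalysed methanolysis cleaves to the phenol.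

Step 5
Reactants: 13 3,5‑dibromo‑2‑[3,4,5‑tribromo‑2‑(2,4‑dibromophenoxy)phenoxy]phenol
Product: 14 3,5‑dibromo‑2‑[3,4,5‑tribromo‑2‑(2,4‑dibromophenoxy)phenoxy]phenyl hydrogen sulfate (bromoiesol A sulfate)
Conditions: SO3·pyridine (4 equiv), pyridine, 40 °C; then Dowex 50W (H+), MeOH–H2O, 0 °C, lyophilise
Reagents that add atoms: sulfur trioxide–pyridine complex, [O-]S(=O)(=O)[n+]1ccccc1
Why: O‑sulfation of the single phenolic OH with SO3·pyridine, where the bromine‑deactivated rings resist C‑sulfonation and cold H+ exchange gives the hydrogen sulfate.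

**Compound list**

1 | 5‑bromo‑2‑iodophenol | Oc1cc(Br)ccc1I | starting material
2 | 2,3,4‑tribromo‑6‑iodophenol | Oc1c(I)cc(Br)c(Br)c1Br | intermediate
3 | 2,4‑dibromo‑1‑iodobenzene | Ic1ccc(Br)cc1Br | starting material
4 | 1,3,5‑trimethoxybenzene | COc1cc(OC)cc(OC)c1 | starting material
5 | 2,4‑dibromo‑1‑[hydroxy(tosyloxy)‑λ3‑iodanyl]benzene | Cc1ccc(cc1)S(=O)(=O)OI(O)c1ccc(Br)cc1Br | intermediate (not isolated)
6 | (2,4‑dibromophenyl)(2,4,6‑trimethoxyphenyl)iodonium tosylate | COc1cc(OC)c([I+]c2ccc(Br)cc2Br)c(OC)c1.Cc1ccc(cc1)S(=O)(=O)[O-] | intermediate (not isolated)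
7 | 1,2,3‑tribromo‑4‑(2,4‑dibromophenoxy)‑5‑iodobenzene | Ic1cc(Br)c(Br)c(Br)c1Oc1ccc(Br)cc1Br | intermediate
8 | 3,5‑dibromo‑2‑hydroxybenzaldehyde | O=Cc1cc(Br)cc(Br)c1O | starting material
9 | 1,2,3‑tribromo‑4‑(2,4‑dibromophenoxy)‑5‑[hydroxy(tosyloxy)‑λ3‑iodanyl]benzene | Cc1ccc(cc1)S(=O)(=O)OI(O)c1cc(Br)c(Br)c(Br)c1Oc1ccc(Br)cc1Br | intermediate (not isolated)
10 | [3,4,5‑tribromo‑2‑(2,4‑dibromophenoxy)phenyl](2,4,6‑trimethoxyphenyl)iodonium tosylate | COc1cc(OC)c([I+]c2cc(Br)c(Br)c(Br)c2Oc2ccc(Br)cc2Br)c(OC)c1.Cc1ccc(cc1)S(=O)(=O)[O-] | intermediate (not isolated)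
11 | 3,5‑dibromo‑2‑[3,4,5‑tribromo‑2‑(2,4‑dibromophenoxy)phenoxy]benzaldehyde | O=Cc1cc(Br)cc(Br)c1Oc1cc(Br)c(Br)c(Br)c1Oc1ccc(Br)cc1Br | intermediate
12 | 3,5‑dibromo‑2‑[3,4,5‑tribromo‑2‑(2,4‑dibromophenoxy)phenoxy]phenyl formate | O=COc1cc(Br)cc(Br)c1Oc1cc(Br)c(Br)c(Br)c1Oc1ccc(Br)cc1Br | intermediate (not isolated)
13 | 3,5‑dibromo‑2‑[3,4,5‑tribromo‑2‑(2,4‑dibromophenoxy)phenoxy]phenol | Oc1cc(Br)cc(Br)c1Oc1cc(Br)c(Br)c(Br)c1Oc1ccc(Br)cc1Br | intermediate
14 | 3,5‑dibromo‑2‑[3,4,5‑tribromo‑2‑(2,4‑dibromophenoxy)phenoxy]phenyl hydrogen sulfate (bromoiesol A sulfate) | O=S(=O)(O)Oc1cc(Br)cc(Br)c1Oc1cc(Br)c(Br)c(Br)c1Oc1ccc(Br)cc1Br | target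

**Totals**

Total step count: 5. Longest linear sequence: 5 (1 → 2 → 7 → 11 → 13 → 14).

**Three steps most likely to fail, with fallbacks**

Step 3 (key union). Three things can go wrong:
- oxidation of the electron‑poor iodide 7 may be slow;
- the λ3‑iodane 9 could cyclise onto the neighbouring aryloxy ring;
- the phenoxide of 8 is hindered and weakly nucleophilic, and m‑chlorobenzoate competes for the iodonium.

The fallback sets out from 7 and returns at 11 by a normal‑polarity SNAr. Iodine–magnesium exchange on 7 (i‑PrMgCl·LiCl, THF, −40 °C) gives [3,4,5‑tribromo‑2‑(2,4‑dibromophenoxy)phenyl]magnesium chloride F1. Trapping with B(OMe)3 gives dimethyl [3,4,5‑tribromo‑2‑(2,4‑dibromophenoxy)phenyl]boronate F2. Oxidation in the same flask (H2O2, NaOH) gives 3,4,5‑tribromo‑2‑(2,4‑dibromophenoxy)phenol F3. This phenoxide displaces fluoride from purchased 3,5‑dibromo‑2‑fluorobenzaldehyde F4 (K2CO3, DMF, 60 °C), where only the C–F bond is activated by the ortho formyl group, to give 11.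

Step 1. The second bromination, at the crowded ortho position, competes with ipso‑bromodeiodination. The fallback introduces iodine last by a Sandmeyer reaction; it sets out from 3 and returns at 7. Compound 3 is converted with 4 into iodonium salt 6 as in step 2(i)–(ii), and 6 is isolated by precipitation with Et2O. Purchased 5‑bromo‑2‑nitrophenol F5 is dibrominated (Br2, AcOH; OH, NO2 and Br all direct to the same two carbons) to 2,3,4‑tribromo‑6‑nitrophenol F6. F6 is O‑arylated with 6 (K2CO3, MeCN, 70 °C) to 1,2,3‑tribromo‑4‑(2,4‑dibromophenoxy)‑5‑nitrobenzene F7. Reduction (Fe, NH4Cl, EtOH–H2O) gives 3,4,5‑tribromo‑2‑(2,4‑dibromophenoxy)aniline F8. Diazotisation (NaNO2, TsOH, MeCN–H2O, 10 °C) gives 3,4,5‑tribromo‑2‑(2,4‑dibromophenoxy)benzenediazonium tosylate F9, which KI converts in the same flask into 7.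

Step 4. The aryl group is electron‑poor, so hydride migration to the benzoic acid may compete with aryl migration. The fallback sets out from 11 and returns at 13 through a methyl ketone, where the competition is aryl against methyl. MeMgBr (THF, −78 °C) adds to 11 to give racemic 1‑{3,5‑dibromo‑2‑[3,4,5‑tribromo‑2‑(2,4‑dibromophenoxy)phenoxy]phenyl}ethan‑1‑ol F10. Dess–Martin oxidation gives 1‑{3,5‑dibromo‑2‑[3,4,5‑tribromo‑2‑(2,4‑dibromophenoxy)phenoxy]phenyl}ethan‑1‑one F11. Baeyer–Villiger oxidation with CF3CO3H (TFAA, urea·H2O2, Na2HPO4, CH2Cl2) gives 3,5‑dibromo‑2‑[3,4,5‑tribromo‑2‑(2,4‑dibromophenoxy)phenoxy]phenyl acetate F12. Methanolysis (K2CO3, MeOH) gives 13.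

**Further compounds**

F1 | step 3 | [3,4,5‑tribromo‑2‑(2,4‑dibromophenoxy)phenyl]magnesium chloride | Cl[Mg]c1cc(Br)c(Br)c(Br)c1Oc1ccc(Br)cc1Br
F2 | step 3 | dimethyl [3,4,5‑tribromo‑2‑(2,4‑dibromophenoxy)phenyl]boronate | COB(OC)c1cc(Br)c(Br)c(Br)c1Oc1ccc(Br)cc1Br
F3 | step 3 | 3,4,5‑tribromo‑2‑(2,4‑dibromophenoxy)phenol | Oc1cc(Br)c(Br)c(Br)c1Oc1ccc(Br)cc1Br
F4 | step 3 | 3,5‑dibromo‑2‑fluorobenzaldehyde (purchased) | O=Cc1cc(Br)cc(Br)c1F
F5 | step 1 | 5‑bromo‑2‑nitrophenol (purchased) | Oc1cc(Br)ccc1[N+](=O)[O-]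
F6 | step 1 | 2,3,4‑tribromo‑6‑nitrophenol | Oc1c([N+](=O)[O-])cc(Br)c(Br)c1Br
F7 | step 1 | 1,2,3‑tribromo‑4‑(2,4‑dibromophenoxy)‑5‑nitrobenzene | [O-][N+](=O)c1cc(Br)c(Br)c(Br)c1Oc1ccc(Br)cc1Br
F8 | step 1 | 3,4,5‑tribromo‑2‑(2,4‑dibromophenoxy)aniline | Nc1cc(Br)c(Br)c(Br)c1Oc1ccc(Br)cc1Br
F9 | step 1 | 3,4,5‑tribromo‑2‑(2,4‑dibromophenoxy)benzenediazonium tosylate | N#[N+]c1cc(Br)c(Br)c(Br)c1Oc1ccc(Br)cc1Br.Cc1ccc(cc1)S(=O)(=O)[O-]
F10 | step 4 | 1‑{3,5‑dibromo‑2‑[3,4,5‑tribromo‑2‑(2,4‑dibromophenoxy)phenoxy]phenyl}ethan‑1‑ol (racemic) | CC(O)c1cc(Br)cc(Br)c1Oc1cc(Br)c(Br)c(Br)c1Oc1ccc(Br)cc1Br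
F11 | step 4 | 1‑{3,5‑dibromo‑2‑[3,4,5‑tribromo‑2‑(2,4‑dibromophenoxy)phenoxy]phenyl}ethan‑1‑one | CC(=O)c1cc(Br)cc(Br)c1Oc1cc(Br)c(Br)c(Br)c1Oc1ccc(Br)cc1Br
F12 | step 4 | 3,5‑dibromo‑2‑[3,4,5‑tribromo‑2‑(2,4‑dibromophenoxy)phenoxy]phenyl acetate | CC(=O)Oc1cc(Br)cc(Br)c1Oc1cc(Br)c(Br)c(Br)c1Oc1ccc(Br)cc1Br
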